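**Plan**
Retrosynthetic cuts, in order: the O–CH3 placeholder on unit C; C2–O1 and C2–C3 of unit B (C2 leaves as carbon monoxide); the biaryl bond C6(A)–C8(B); C3–C4 and C2–O1 of unit C; the O–CH2 bond on O7 of unit A; pyranone A.
Enabling feature: in unit B the lactone carbon C2 is a one-carbon bridge between O1 (on C8a) and C3, and C3=C4 sits on C4a next to C8a. Without C2 the unit is a 2-vinylphenol, so ring B can go through the crowded aryl–aryl coupling as a monocyclic resorcinol-type styrene.
Forward order: pyranone A (Wittig–lactonisation), pyranone C on an oxyacetic acid tether (Perkin), biaryl bond (Suzuki–Miyaura), pyranone B last (palladium, CO), then demethylation.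
Ring B is metalated at the aldehyde level, before the vinyl group exists, and its MOM groups are removed without Brønsted acid. The vinylresorcinol tolerates neither butyllithium nor strong acid.
Stereochemistry: the target has no stereocentre, and the three C3=C4 bonds are cis by ring constraint.

Key step: step 10

Assumption: the C6(A)–C8(B) axis carries three oxygen ortho substituents and one hydrogen and is drawn without axial configuration, so the material is made as the racemic or freely interconverting mixture of rotamers.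

Step 1
Reactants: 1 5-bromo-2,4-dihydroxybenzaldehyde
Product: 3 6-bromo-7-hydroxychromen-2-one, via ethyl (E)-5-bromo-2,4-dihydroxycinnamate 2 (not isolated)
Conditions: Ph3P=CHCO2Et (1.2 equiv), PhNEt2, reflux
Reagents that add atoms: ethyl (triphenylphosphoranylidene)acetate, CCOC(=O)C=P(c1ccccc1)(c1ccccc1)c1ccccc1
Why: Wittig olefination of a salicylaldehyde with a stabilised ylide, followed by thermal E-to-Z isomerisation and lactonisation in boiling diethylaniline, is a standard one-pot coumarin synthesis that tolerates free phenols and aryl bromides.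

Step 2
Reactants: 3 6-bromo-7-hydroxychromen-2-one; 4 tert-butyl bromoacetate
Product: 5 tert-butyl 2-[(6-bromo-2-oxochromen-7-yl)oxy]acetate
Conditions: K2CO3, acetone, reflux
Reagents that add atoms: none
Why: Williamson ether synthesis between the only, fairly acidic, phenol of 3 and a primary α-bromo ester should be fast under carbonate conditions that leave the lactone closed.

Step 3
Reactants: 5 tert-butyl 2-[(6-bromo-2-oxochromen-7-yl)oxy]acetate
Product: 6 2-[(6-bromo-2-oxochromen-7-yl)oxy]acetic acid
Conditions: TFA, CH2Cl2, rt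
Reagents that add atoms: none
Why: Acidolysis of a tert-butyl ester with loss of isobutene frees the acid without the hydroxide that would open the pyranone of unit A.

Step 4
Reactants: 6 2-[(6-bromo-2-oxochromen-7-yl)oxy]acetic acid; 7 2-hydroxy-4-methoxybenzaldehyde
Product: 9 6-bromo-7-[(7-methoxy-2-oxochromen-3-yl)oxy]chromen-2-one, via aryl ester 8 (not isolated)
Conditions: Ac2O, Et3N, 120 °C
Reagents that add atoms: none
Why: In this Perkin–Oglialoro condensation acetic anhydride activates 6 so that it acylates the phenol of 7, and the oxygen-flanked CH2 of ester 8 (more acidic than an acetyl CH3) then closes onto the aldehyde by intramolecular aldol condensation, the established route from aryloxyacetic acids to 3-aryloxycoumarins.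

Step 5
Reactants: 10 2,4-dihydroxybenzaldehyde
Product: 11 2,4-bis(methoxymethoxy)benzaldehyde
Conditions: NaH (2.5 equiv), MOMCl (2.5 equiv), DMF, 0 °C to rt
Reagents that add atoms: chloromethyl methyl ether, COCCl
Why: Williamson-type O-alkylation of both phenoxides, where full deprotonation with NaH overcomes the hydrogen bond of the C2 hydroxyl to the aldehyde and the MOM groups later direct the metalation.

Step 6
Reactants: 11 2,4-bis(methoxymethoxy)benzaldehyde
Product: 14 2,4-bis(methoxymethoxy)-3-(4,4,5,5-tetramethyl-1,3,2-dioxaborolan-2-yl)benzaldehyde, via lithium amino alkoxide 12 (not isolated), via C3-aryllithium 13 (not isolated)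
Conditions: N-methylpiperazine, n-BuLi, THF, −20 °C, then 11; n-BuLi (1.5 equiv), −20 to 0 °C; iPrOBpin (3 equiv), −78 °C to rt; aq NH4Cl
Reagents that add atoms: 2-isopropoxy-4,4,5,5-tetramethyl-1,3,2-dioxaborolane, CC(C)OB1OC(C)(C)C(C)(C)O1
Why: This is directed ortho-metalation with in situ protection of the aldehyde as its lithium α-amino alkoxide: adduct 12 shields the formyl group, the C3–H between two chelating OMOM groups is by far the most acidic ring position, and metalating at the aldehyde level avoids the carbolithiation that butyllithium would inflict on the corresponding styrene.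

Step 7
Reactants: 14 2,4-bis(methoxymethoxy)-3-(4,4,5,5-tetramethyl-1,3,2-dioxaborolan-2-yl)benzaldehyde
Product: 15 2-[3-ethenyl-2,6-bis(methoxymethoxy)phenyl]-4,4,5,5-tetramethyl-1,3,2-dioxaborolane
Conditions: MePPh3Br (1.3 equiv), KOtBu (1.2 equiv), THF, 0 °C
Reagents that add atoms: methyltriphenylphosphonium bromide, C[P+](c1ccccc1)(c1ccccc1)c1ccccc1.[Br-]
Why: Wittig methylenation of an aromatic aldehyde with the non-stabilised ylide is fast at 0 °C and is routinely run on formyl-substituted aryl pinacolboronates, whose boron binds the ylide only reversibly.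

Step 8
Reactants: 9 6-bromo-7-[(7-methoxy-2-oxochromen-3-yl)oxy]chromen-2-one; 15 2-[3-ethenyl-2,6-bis(methoxymethoxy)phenyl]-4,4,5,5-tetramethyl-1,3,2-dioxaborolane (1.5 equiv)
Product: 16 6-[3-ethenyl-2,6-bis(methoxymethoxy)phenyl]-7-[(7-methoxy-2-oxochromen-3-yl)oxy]chromen-2-one
Conditions: Pd(OAc)2 (5 mol %), SPhos (10 mol %), K3PO4, dioxane–H2O, 80 °C
Reagents that add atoms: none
Why: Suzuki–Miyaura coupling with the bulky, electron-rich biarylphosphine SPhos is the established solution for tri-ortho-substituted biaryls from 2,6-dialkoxyarylboron reagents; the bromide on the electron-poor coumarin adds readily to zerovalent palladium, and phosphate base at moderate temperature should spare the MOM ethers, lactones and vinyl group.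

Step 9
Reactants: 16 6-[3-ethenyl-2,6-bis(methoxymethoxy)phenyl]-7-[(7-methoxy-2-oxochromen-3-yl)oxy]chromen-2-one
Product: 18 6-(3-ethenyl-2,6-dihydroxyphenyl)-7-[(7-methoxy-2-oxochromen-3-yl)oxy]chromen-2-one, via bis(trimethylsilyl) ether 17 (not isolated)
Conditions: TMSOTf (4 equiv), 2,2′-bipyridyl (6 equiv), MeCN, 0 °C to rt; then H2O
Reagents that add atoms: none
Why: In the silyl triflate–bipyridyl cleavage of aromatic MOM ethers the acetal oxygen is silylated, bipyridyl carries off the methoxymethyl fragment and buffers the medium, and water hydrolyses the aryl silyl ethers of 17, so the easily protonated 4-vinylresorcinol unit never meets an acid stronger than a pyridinium salt and should escape the cationic oligomerisation that HCl in methanol would invite.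

Step 10
Reactants: 18 6-(3-ethenyl-2,6-dihydroxyphenyl)-7-[(7-methoxy-2-oxochromen-3-yl)oxy]chromen-2-one; 19 carbon monoxide
Product: 20 7-hydroxy-8-{7-[(7-methoxy-2-oxochromen-3-yl)oxy]-2-oxochromen-6-yl}chromen-2-one
Conditions: Pd(OAc)2 (10 mol %), 1,4-benzoquinone (1.5 equiv), CO (5 bar), MeCN, 100 °C
Reagents that add atoms: none
Why: The hydroxyl on C2′ of ring B, the one next to the vinyl group, exchanges with acetate on divalent palladium, carbon monoxide inserts into the Pd–O bond, and the resulting aryloxycarbonylpalladium adds across the neighbouring alkene, delivering the acyl carbon to the CH2 terminus and the metal to the benzylic carbon. β-Hydride elimination then installs the C3=C4 double bond, and benzoquinone returns zerovalent palladium to the divalent state while also suppressing radical polymerisation of the styrene; this is the known palladium-catalysed oxidative cyclocarbonylation of 2-vinylphenols to coumarins, here applied to a larger phenol. Pyranone B closes by a 6-endo-trig acylpalladation, with C2–O1 made first and C2–C3 as the ring-closing bond; the 5-exo alternative would give a strained benzofuranone and a primary alkylpalladium without benzylic stabilisation. No stereocentre is formed. The selectivity needed is between the two phenols of ring B, and the substrate settles it: the C6′ hydroxyl lies para to the vinyl group, so an aryloxycarbonylpalladium formed there has no alkene within reach and simply reverts by decarbonylation. The C3=C4 bonds of units A and C are electron-poor, internal and remote from any phenol and should stay inert.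

Step 11
Reactants: 20 7-hydroxy-8-{7-[(7-methoxy-2-oxochromen-3-yl)oxy]-2-oxochromen-6-yl}chromen-2-one
Product: 22 7-hydroxy-8-{7-[(7-hydroxy-2-oxochromen-3-yl)oxy]-2-oxochromen-6-yl}chromen-2-one, via bis(dibromoboryl) ether 21 (not isolated)
Conditions: BBr3 (8 equiv), CH2Cl2, −78 °C to rt; then H2O
Reagents that add atoms: none
Why: In this Lewis-acid aryl methyl ether cleavage bromide can attack only the one sp3 carbon bound to an ether oxygen, the O–CH3 of unit C, whereas the C7(A)–O–C3(C) ether joins two sp2 carbons and the three lactones merely bind the excess BBr3 reversibly until the aqueous quench.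

**Compound list**
1 | 5-bromo-2,4-dihydroxybenzaldehyde | O=Cc1cc(Br)c(O)cc1O | starting material
2 | ethyl (E)-3-(5-bromo-2,4-dihydroxyphenyl)prop-2-enoate | CCOC(=O)/C=C/c1cc(Br)c(O)cc1O | intermediate
3 | 6-bromo-7-hydroxychromen-2-one | O=c1ccc2cc(Br)c(O)cc2o1 | intermediate
4 | tert-butyl bromoacetate | CC(C)(C)OC(=O)CBr | starting material
5 | tert-butyl 2-[(6-bromo-2-oxochromen-7-yl)oxy]acetate | CC(C)(C)OC(=O)COc1cc2oc(=O)ccc2cc1Br | intermediate
6 | 2-[(6-bromo-2-oxochromen-7-yl)oxy]acetic acid | O=C(O)COc1cc2oc(=O)ccc2cc1Br | intermediate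
7 | 2-hydroxy-4-methoxybenzaldehyde | COc1ccc(C=O)c(O)c1 | starting material
8 | 2-formyl-5-methoxyphenyl 2-[(6-bromo-2-oxochromen-7-yl)oxy]acetate | COc1ccc(C=O)c(OC(=O)COc2cc3oc(=O)ccc3cc2Br)c1 | intermediate
9 | 6-bromo-7-[(7-methoxy-2-oxochromen-3-yl)oxy]chromen-2-one | COc1ccc2cc(Oc3cc4oc(=O)ccc4cc3Br)c(=O)oc2c1 | intermediate
10 | 2,4-dihydroxybenzaldehyde | O=Cc1ccc(O)cc1O | starting material
11 | 2,4-bis(methoxymethoxy)benzaldehyde | COCOc1ccc(C=O)c(OCOC)c1 | intermediate
12 | lithium [2,4-bis(methoxymethoxy)phenyl](4-methylpiperazin-1-yl)methanolate (racemic, transient) | COCOc1ccc(C(O[Li])N2CCN(C)CC2)c(OCOC)c1 | intermediate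
13 | lithium [3-lithio-2,4-bis(methoxymethoxy)phenyl](4-methylpiperazin-1-yl)methanolate (racemic, transient) | COCOc1ccc(C(O[Li])N2CCN(C)CC2)c(OCOC)c1[Li] | intermediate
14 | 2,4-bis(methoxymethoxy)-3-(4,4,5,5-tetramethyl-1,3,2-dioxaborolan-2-yl)benzaldehyde | COCOc1ccc(C=O)c(OCOC)c1B2OC(C)(C)C(C)(C)O2 | intermediate
15 | 2-[3-ethenyl-2,6-bis(methoxymethoxy)phenyl]-4,4,5,5-tetramethyl-1,3,2-dioxaborolane | C=Cc1ccc(OCOC)c(B2OC(C)(C)C(C)(C)O2)c1OCOC | intermediate
16 | 6-[3-ethenyl-2,6-bis(methoxymethoxy)phenyl]-7-[(7-methoxy-2-oxochromen-3-yl)oxy]chromen-2-one | C=Cc1ccc(OCOC)c(-c2cc3ccc(=O)oc3cc2Oc2cc3ccc(OC)cc3oc2=O)c1OCOC | intermediate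
17 | 6-[3-ethenyl-2,6-bis(trimethylsilyloxy)phenyl]-7-[(7-methoxy-2-oxochromen-3-yl)oxy]chromen-2-one | C=Cc1ccc(O[Si](C)(C)C)c(-c2cc3ccc(=O)oc3cc2Oc2cc3ccc(OC)cc3oc2=O)c1O[Si](C)(C)C | intermediate
18 | 6-(3-ethenyl-2,6-dihydroxyphenyl)-7-[(7-methoxy-2-oxochromen-3-yl)oxy]chromen-2-one | C=Cc1ccc(O)c(-c2cc3ccc(=O)oc3cc2Oc2cc3ccc(OC)cc3oc2=O)c1O | intermediate
19 | carbon monoxide | [C-]#[O+] | starting material
20 | 7-hydroxy-8-{7-[(7-methoxy-2-oxochromen-3-yl)oxy]-2-oxochromen-6-yl}chromen-2-one | O=c1ccc2ccc(O)c(-c3cc4ccc(=O)oc4cc3Oc3cc4ccc(OC)cc4oc3=O)c2o1 | intermediate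
21 | bis(dibromoboryl) ether of the target (both phenol oxygens as O–BBr2) | O=c1ccc2cc(-c3c(OB(Br)Br)ccc4ccc(=O)oc34)c(Oc3cc4ccc(OB(Br)Br)cc4oc3=O)cc2o1 | intermediate
22 | 7-hydroxy-8-{7-[(7-hydroxy-2-oxochromen-3-yl)oxy]-2-oxochromen-6-yl}chromen-2-one (CNP0215289.0) | O=c1ccc2cc(-c3c(O)ccc4ccc(=O)oc34)c(Oc3cc4ccc(O)cc4oc3=O)cc2o1 | target

Total step count: 11. Longest linear sequence: 8 steps (steps 1–4, then 8–11). The ring B branch (steps 5–7) joins at step 8.

**Steps most likely to fail**

Risk 1, step 10. The palladium aryloxide has to form at a phenol squeezed between the vinyl group and unit A. If this is slow, thermal or metal-induced oligomerisation of the electron-rich styrene, or precipitation of palladium metal, may overtake carbonylation.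
The fallback swaps carbonylation for ring-closing metathesis; it sets out from 18 and returns at 20.
- Acryloyl chloride and Et3N in CH2Cl2 at 0 °C should acylate both phenols to give 4-ethenyl-2-{7-[(7-methoxy-2-oxochromen-3-yl)oxy]-2-oxochromen-6-yl}benzene-1,3-diyl diprop-2-enoate F1.
- The second-generation Grubbs catalyst in dilute toluene at 80 °C should close only the acrylate that lies ortho to the vinyl group, giving 8-{7-[(7-methoxy-2-oxochromen-3-yl)oxy]-2-oxochromen-6-yl}-2-oxochromen-7-yl prop-2-enoate F2.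
- Brief methanolysis of the remaining aryl acrylate (K2CO3, MeOH, 0 °C, mild acidic work-up) delivers 20.

Risk 2, step 8. Transmetalation at a boron flanked by two alkoxy groups is slow. Protodeboronation of the boronate and Heck-type arylation of its vinyl group by the arylpalladium bromide can both outrun the coupling.
The fallback reverses the polarity of the partners and postpones the olefination; it sets out from 11 and 9 and returns at 16.
- Aryllithium 13, generated from 11 through 12 as in step 6, is quenched with I2 to give 3-iodo-2,4-bis(methoxymethoxy)benzaldehyde F3.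
- Bromide 9 undergoes Miyaura borylation (PdCl2(dppf), B2pin2, KOAc, dioxane, 90 °C) to 7-[(7-methoxy-2-oxochromen-3-yl)oxy]-6-(4,4,5,5-tetramethyl-1,3,2-dioxaborolan-2-yl)chromen-2-one F4, whose boron has only one ortho substituent.
- Suzuki–Miyaura coupling of F3 with F4 (Pd(OAc)2, SPhos, K3PO4) should give 2,4-bis(methoxymethoxy)-3-{7-[(7-methoxy-2-oxochromen-3-yl)oxy]-2-oxochromen-6-yl}benzaldehyde F5, with no alkene present.
- One equivalent of Ph3P=CH2 at −78 °C, where the aldehyde outcompetes the lactones, converts F5 into 16.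

Risk 3, step 9. Electrophilic activation of two hindered acetals next to a very electron-rich styrene may trigger protonation or silylation of the vinyl group followed by cationic oligomerisation. It may also stall at partial cleavage.
The fallback replaces electrophilic acetal cleavage by fluoride-induced fragmentation; it sets out from 10 and returns at 18.
- SEMCl and NaH in DMF give 2,4-bis{[2-(trimethylsilyl)ethoxy]methoxy}benzaldehyde F6.
- The chemistry of steps 6 to 8 is repeated on F6. It runs through the SEM-protected lithium amino alkoxide F7 and the SEM-protected C3-aryllithium F8 to the SEM-protected boronate aldehyde F9.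
- Wittig methylenation of F9 gives the SEM-protected styrene boronate F10, and Suzuki–Miyaura coupling of F10 with 9 gives the bis-SEM biaryl F11.
- TBAF in THF at 45 °C, then aq NH4Cl, should release 18 from F11 under non-acidic conditions.

**Further compounds**
F1 | step 10 | 4-ethenyl-2-{7-[(7-methoxy-2-oxochromen-3-yl)oxy]-2-oxochromen-6-yl}benzene-1,3-diyl diprop-2-enoate | C=Cc1ccc(OC(=O)C=C)c(-c2cc3ccc(=O)oc3cc2Oc2cc3ccc(OC)cc3oc2=O)c1OC(=O)C=C
F2 | step 10 | 8-{7-[(7-methoxy-2-oxochromen-3-yl)oxy]-2-oxochromen-6-yl}-2-oxochromen-7-yl prop-2-enoate | O=c1ccc2ccc(OC(=O)C=C)c(-c3cc4ccc(=O)oc4cc3Oc3cc4ccc(OC)cc4oc3=O)c2o1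
F3 | step 8 | 3-iodo-2,4-bis(methoxymethoxy)benzaldehyde | COCOc1ccc(C=O)c(OCOC)c1I
F4 | step 8 | 7-[(7-methoxy-2-oxochromen-3-yl)oxy]-6-(4,4,5,5-tetramethyl-1,3,2-dioxaborolan-2-yl)chromen-2-one | COc1ccc2cc(Oc3cc4oc(=O)ccc4cc3B5OC(C)(C)C(C)(C)O5)c(=O)oc2c1
F5 | step 8 | 2,4-bis(methoxymethoxy)-3-{7-[(7-methoxy-2-oxochromen-3-yl)oxy]-2-oxochromen-6-yl}benzaldehyde | O=Cc1ccc(OCOC)c(-c2cc3ccc(=O)oc3cc2Oc2cc3ccc(OC)cc3oc2=O)c1OCOC
F6 | step 9 | 2,4-bis{[2-(trimethylsilyl)ethoxy]methoxy}benzaldehyde | O=Cc1ccc(OCOCC[Si](C)(C)C)cc1OCOCC[Si](C)(C)C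
F7 | step 9 | lithium (2,4-bis{[2-(trimethylsilyl)ethoxy]methoxy}phenyl)(4-methylpiperazin-1-yl)methanolate (racemic, transient) | [Li]OC(c1ccc(OCOCC[Si](C)(C)C)cc1OCOCC[Si](C)(C)C)N1CCN(C)CC1
F8 | step 9 | lithium (3-lithio-2,4-bis{[2-(trimethylsilyl)ethoxy]methoxy}phenyl)(4-methylpiperazin-1-yl)methanolate (racemic, transient) | [Li]OC(c1ccc(OCOCC[Si](C)(C)C)c([Li])c1OCOCC[Si](C)(C)C)N1CCN(C)CC1
F9 | step 9 | 3-(4,4,5,5-tetramethyl-1,3,2-dioxaborolan-2-yl)-2,4-bis{[2-(trimethylsilyl)ethoxy]methoxy}benzaldehyde | O=Cc1ccc(OCOCC[Si](C)(C)C)c(B2OC(C)(C)C(C)(C)O2)c1OCOCC[Si](C)(C)C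
F10 | step 9 | 2-(3-ethenyl-2,6-bis{[2-(trimethylsilyl)ethoxy]methoxy}phenyl)-4,4,5,5-tetramethyl-1,3,2-dioxaborolane | C=Cc1ccc(OCOCC[Si](C)(C)C)c(B2OC(C)(C)C(C)(C)O2)c1OCOCC[Si](C)(C)C
F11 | step 9 | 6-(3-ethenyl-2,6-bis{[2-(trimethylsilyl)ethoxy]methoxy}phenyl)-7-[(7-methoxy-2-oxochromen-3-yl)oxy]chromen-2-one | C=Cc1ccc(OCOCC[Si](C)(C)C)c(-c2cc3ccc(=O)oc3cc2Oc2cc3ccc(OC)cc3oc2=O)c1OCOCC[Si](C)(C)C
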